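# Isogoiazensolide by a three-component union at C7 and C11

Atom numbers follow the germacrane skeleton: C1 ketone, C2=C3 furanone alkene, C4 with methylene C15, C5 carbinol, C6 lactone O–CH, C7, C8 ester O–CH, C9 CH2, C10 quaternary with methyl C14, C11=C13, C12 lactone carbonyl.

## Analysis of the target

Target 27 is a furanoheliangolide built on a ten-membered carbocycle (C1–C10). An oxygen bridges C3 and C10, so that C10, C1, C2, C3 and this oxygen form a 3(2H)-furanone. An α-methylene-γ-butyrolactone (ring O, C12, C11 with C13) is fused on the C6–C7 bond. There are five stereocentres: C5 (R), C6 (S), C7 (R) and C8 (S) are contiguous, and C10 (R) is quaternary and cut off from them by the C9 methylene. H6 and H7 are trans, the C5 hydroxyl is anti to the C6 lactone oxygen, and the C8 oxygen is syn to both the C6 and the C10 oxygen along the chain. The molecule carries three conjugate acceptors (methylene lactone, methacrylate, and the furanone cross-conjugated with C4=C15) and an allylic alcohol, so strong bases and nucleophiles are excluded late in the route. The difficulty lies in the strained bridged medium ring, in a stereotetrad that must be set in an open chain or during ring closure, and in C10, which receives no induction from the other centres. The strategy rests on the lactone being a saturated butenolide: C7 is its β-carbon and C11 its α-carbon. A C8 nucleophile and a C13 electrophile can therefore be added across C7=C11 of a butenolide that already holds C5 and C6, anti to the C6 substituent.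

## Retrosynthetic reasoning

**C11=C13.** Target 27 is traced to the Mannich base 25. The most reactive acceptor of the molecule is kept as a dimethylaminomethyl group and released last by N-methylation and elimination. Nothing else has to be built at that stage.

**C4–C5.** Macrocycle 25 is cut between C4 and C5. A carbinol next to a 1,1-disubstituted alkene is the signature of an alkenyl halide adding to an aldehyde, so bromo-aldehyde 24 is the precursor. Cutting here leaves the furanone and the lactone intact as two rigid anchors, and only one new stereocentre (C5) forms in the closure, next to C6, which can steer it.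

**C5 oxidation level and the C3–O bond.** Aldehyde 24 comes from silyl ether 22 through alcohol 23. Furanone 22 is opened at the C3–O bond to the α′-hydroxy ynone 20. The forward reaction is an oxa-Michael closure of the C10 hydroxyl onto C3, which fixes the furanone regiochemistry without any control element.

**C3–C4 and C1–C2.** Ynone 20 is the oxidation product of diol 19. Its bromoalkene (C4, C15) is attached by alkyne–halide coupling to the terminal alkyne 18. Alkyne 18 arises from a two-carbon acetylide and the α-hydroxy aldehyde 17, which comes from acetonide 15 through diol 16. C1 and C10 thus stay tied together as a ketal until the acetylide is needed.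

**C8 oxygen.** Ester 15 is the methacrylate of alcohol 14. Acylating at this point lets the ester serve as the protecting group of C8–OH, so that the C5 hydroxyl formed at the end needs no differentiation. Alcohol 14 comes from ketone 13 by reagent-controlled reduction, and 13 from dithiane 12. C8 thus travels at the ketone level through the carbon–carbon bond formation.

**C7–C8 and C11–C13 (key disconnection).** Mannich base 12 is cut at both bonds into dithiane 6, butenolide 8 and iminium salt 9. The C6 centre of 8 controls C7; 6 brings C10 from a chiral epoxide; 9 brings C13. Two of the five stereocentres come from purchased building blocks and a third is set by the first of them.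

**Fragments.** Dithiane 6 is the acetonide of diol 5, made by opening epoxide 2 with the anion of 1 at its methylene carbon. This gives C8–C9 and leaves the quaternary C10 untouched. Butenolide 8 is the silyl ether of 7.

## Alternatives that were turned down

**Alternative 1:** The lactone carbonyl C12 is removed as carbon monoxide, cutting O–C12 and C11–C12. In the forward sense the bicyclic ethynyl carbinol A2 (C7 ethynyl, C6–OH free, C5 silyl ether) is cyclocarbonylated with PdCl2, SnCl2 and PPh3 under CO to the silyl ether A1 of the target.
- For it: the methylene lactone appears in one catalytic step, in final form, at the very end. On this point it is stronger than the chosen route, which carries a masked amine through thirteen steps and needs a separate unveiling.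
- Against it: A2 must be assembled as a ten-membered bridged ring with a propargylic C7 centre trans to C6–OH and flanked by the C5 and C8 oxygens, without the lactone to organise the chain. The Lewis-acidic tin and palladium mixture meets the dienone, the methacrylate and a C4=C15 alkene placed close to the alkyne, so carbopalladation and isomerisation pathways are open. A silyl group must still be removed from A1 in the presence of three acceptors.
- In its place the chosen strategy takes C6 from a commercial butenolide and sets C7 from it while forming two carbon–carbon bonds.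

**Alternative 2:** The carbocycle is cut at C9–C10. In the forward sense the open-chain bis(enol silane) A4 (a 2-methyl-3-siloxyfuran tethered to the C8 enol silane) is oxidised at a carbon anode to the bicyclic keto-furanone A3.
- For it: one redox step closes the ring, creates quaternary C10 and delivers the furanone from a linear precursor. In step economy for the core it is stronger than the chosen route.
- Against it: C10 would be set by the facial choice of a radical cation on a planar furan inside a ten-membered transition state, with no stereocentre nearby. Solvent capture competes with a medium-ring closure. A3 still lacks C15 and C13 and has C8 as a ketone. Methylenation at C4, which is γ to C1 through the vinylogous ester, has no dependable method.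
- In its place the chosen strategy brings C10 in from a chiral epoxide and both methylene carbons in with the building blocks.

**Alternative 3:** The carbocycle is cut at C2–C3 and re-joined through sulfur. In the forward sense the eleven-membered S-(2-oxoalkyl) thioester A6 is treated with LiBr, Et3N and P(OMe)3, and an Eschenmoser sulfide contraction gives the ten-membered 1,3-diketone A5.
- For it: the ring is first closed by carbon–sulfur bond formation, which is easier than any carbon–carbon medium-ring closure, and all five stereocentres are in place before cyclisation. On both points it is stronger than the chromium-mediated closure of the chosen route, which sets C5 during ring formation. A5 would also cyclodehydrate directly to the furanone.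
- Against it: the thioester carbonyl C3 is conjugated with C4=C15, so phosphite, amine and thiolate can add at C15. A5 is a 2-methylene-1,3-dione and more electrophilic still. Three silyl ethers must be told apart, and C13 and the methacrylate are still missing. A6 needs a long linear synthesis in which the C5–C8 tetrad and C10 are each set separately.
- In its place the chosen strategy offers a short convergent assembly and fewer protecting groups.

Key step: step 4

## Route

Assumptions on the chemistry:
- Commercial (S)-2-methylglycidol is used as supplied. Any minor enantiomer would appear after step 4 as a separable diastereomer of 12.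
- 1,1-Dibromoethene is taken as a purchased, stabilised reagent.
- The C1 carbinol of 18 and 19 is a mixture of epimers, which is removed in step 12.

Step 1
Reactants: 1 1,3-dithiane; 2 (S)-2-methylglycidol
Product: 5 (2R)-3-(1,3-dithian-2-yl)-2-methylpropane-1,2-diol, via 2-lithio-1,3-dithiane 3 (not isolated), via lithium alkoxide of the epoxide 4 (not isolated)
Conditions: 1 (2.3 equiv), n-BuLi (2.2 equiv), THF, −30 °C; 2, −30 → 0 °C; aq. NH4Cl
Reagents that add atoms: none
Why: Corey–Seebach epoxide opening; one equivalent of 3 deprotonates the hydroxyl and a second attacks the unhindered epoxide CH2 (C9), so no bond to the quaternary carbon is touched and C10 keeps its configuration. A Payne shift of alkoxide 4 would be degenerate and lead to the same diol.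

Step 2
Reactants: 5 (2R)-3-(1,3-dithian-2-yl)-2-methylpropane-1,2-diol
Product: 6 2-{[(4R)-2,2,4-trimethyl-1,3-dioxolan-4-yl]methyl}-1,3-dithiane
Conditions: Me2C(OMe)2, PPTS (cat.), CH2Cl2, rt
Reagents that add atoms: 2,2-dimethoxypropane, COC(C)(C)OC
Why: Acid-catalysed transketalisation closes the five-membered dioxolane on the 1,2-diol; the dithiane is inert to mild acid.

Step 3
Reactants: 7 (S)-5-(hydroxymethyl)furan-2(5H)-one
Product: 8 (S)-5-[(tert-butyldiphenylsilyloxy)methyl]furan-2(5H)-one
Conditions: TBDPSCl, imidazole, CH2Cl2, 0 °C → rt
Reagents that add atoms: tert-butyl(chloro)diphenylsilane, CC(C)(C)[Si](Cl)(c1ccccc1)c1ccccc1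
Why: Standard silylation of a primary alcohol; the bulky silyl ether later shields one face of the butenolide and survives aqueous acetic acid.

Step 4
Reactants: 6 2-{[(4R)-2,2,4-trimethyl-1,3-dioxolan-4-yl]methyl}-1,3-dithiane; 8 (S)-5-[(tert-butyldiphenylsilyloxy)methyl]furan-2(5H)-one; 9 dimethylmethyleneiminium iodide
Product: 12 trans,trans Mannich base lactone with the C8 dithiane, via lithiated dithiane 10 (not isolated), via lithium lactone enolate 11 (not isolated)
Conditions: 6 (1.2 equiv), n-BuLi, THF, −30 °C; DMPU, −78 °C; 8, −78 °C; 9 (2.5 equiv), −78 → 0 °C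
Reagents that add atoms: none
Why: n-BuLi removes the C8 proton of 6; in THF with DMPU the solvent-separated carbanion 10 attacks the β-carbon (C7) of butenolide 8 instead of the carbonyl, and the lactone enolate 11 is then alkylated at C11 by iminium ion 9 (Mannich reaction). The closest known reaction type is the tandem conjugate addition of 2-lithio-1,3-dithianes to butenolides with enolate trapping, combined with the aminomethylation of lactone enolates by Eschenmoser's salt. No ring is closed; the C7–C8 and C11–C13 bonds form. C7 is controlled by C6 of 8: the silyloxymethyl group blocks its own face, the nucleophile enters anti, and the 6,7-trans lactone results. C11 is controlled by C7: the bulky dithianyl group sends the iminium ion to the opposite face (7,11-trans), and this centre is erased in step 17. The step needs 1,4-addition to win over 1,2-addition and over γ-deprotonation of 8, which would expel the silyloxide; the polar cosolvent, the low temperature and a slight excess of 10 are meant to secure this. The C10 oxygen is γ to the carbanion and cannot be lost by β-elimination, and the acetonide and silyl ether are inert to all three components.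

Step 5
Reactants: 12 trans,trans Mannich base lactone with the C8 dithiane
Product: 13 C8 ketone
Conditions: Hg(ClO4)2·3H2O (2.2 equiv), CaCO3, THF/H2O (5:1), 0 °C
Reagents that add atoms: water, O
Why: Thiophilic divalent mercury activates the hindered dithiane for hydrolysis within minutes, and the carbonate buffer protects the acetonide. The β-acyloxy ketone 13 is kept cold and reduced at once, so that the internal amine cannot trigger loss of the lactone oxygen from C6.

Step 6
Reactants: 13 C8 ketone
Product: 14 (8S)-alcohol
Conditions: (R)-1-methyl-3,3-diphenyltetrahydro-1H,3H-pyrrolo[1,2-c][1,3,2]oxazaborole [(R)-Me-CBS, 0.5–1 equiv], catecholborane (3 equiv), toluene/CH2Cl2, −78 → −40 °C; MeOH, aq. NaHCO3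
Reagents that add atoms: none
Why: Corey–Bakshi–Shibata reduction; with the α-branched ring carbon C7 as the large group and the C9 methylene as the small one, the (R)-catalyst should deliver hydride to the face that gives 8S. Catecholborane binds the amine only reversibly and leaves lactone and acetonide alone.

Step 7
Reactants: 14 (8S)-alcohol
Product: 15 C8 methacrylate
Conditions: methacrylic anhydride, Et3N, DMAP, CH2Cl2, 0 °C → rt
Reagents that add atoms: methacrylic anhydride, C=C(C)C(=O)OC(=O)C(C)=C
Why: DMAP-catalysed acylation with retention at C8; the ester serves from here on as the protecting group of the C8 oxygen, so no later protection or deprotection is needed.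

Step 8
Reactants: 15 C8 methacrylate
Product: 16 C1,C10-diol
Conditions: AcOH/H2O (4:1), 45 °C
Reagents that add atoms: none
Why: Acid hydrolysis of the terminal acetonide at the ketal carbon; the primary tert-butyldiphenylsilyl ether, the ester and the lactone are stable to aqueous acetic acid and the protonated amine is inert.

Step 9
Reactants: 16 C1,C10-diol
Product: 17 α-hydroxy aldehyde
Conditions: SO3·pyridine, DMSO, i-Pr2NEt, CH2Cl2, 0 °C
Reagents that add atoms: none
Why: Parikh–Doering oxidation takes the primary C1 alcohol to the aldehyde; the tertiary C10 hydroxyl cannot be oxidised and C10 has no hydrogen to epimerise. The aldehyde is used directly.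

Step 10
Reactants: 17 α-hydroxy aldehyde
Product: 18 terminal propargylic diol
Conditions: HC≡CMgBr (3.5 equiv), THF, −78 → −30 °C; AcOH
Reagents that add atoms: ethynylmagnesium bromide, C#C[Mg]Br
Why: Grignard addition; the first equivalent deprotonates the C10 hydroxyl, and the resulting magnesium alkoxide chelates and activates the aldehyde, which reacts far faster than the methacrylate or the lactone at this temperature. The new C1 configuration is irrelevant because C1 is oxidised in step 12.

Step 11
Reactants: 18 terminal propargylic diol
Product: 19 2-bromo-enyne diol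
Conditions: CH2=CBr2 (5 equiv), Pd(PPh3)4 (5 mol %), CuI (10 mol %), i-Pr2NH, THF, 0 °C → rt
Reagents that add atoms: 1,1-dibromoethene, C=C(Br)Br
Why: Sonogashira mono-alkynylation of a geminal dibromoalkene; the dihalide inserts zerovalent palladium faster than the bromo-enyne product, and its excess suppresses the second coupling. This attaches C4 and C15 and leaves the alkenyl bromide needed in step 16.

Step 12
Reactants: 19 2-bromo-enyne diol
Product: 20 α′-hydroxy ynone
Conditions: Dess–Martin periodinane, NaHCO3, CH2Cl2, 0 °C
Reagents that add atoms: none
Why: Buffered hypervalent-iodine oxidation of the secondary propargylic alcohol; the tertiary alcohol and the tertiary amine are not oxidised.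

Step 13
Reactants: 20 α′-hydroxy ynone
Product: 22 3(2H)-furanone, via enaminone 21 (not isolated)
Conditions: Et2NH (1.5 equiv), EtOH, 0 °C → rt; AcOH
Reagents that add atoms: none
Why: Et2NH adds to the ynone β-carbon (C3); the C10 hydroxyl then displaces the amine from C3 by addition–elimination, closing the five-membered ring, the classical conversion of α′-hydroxy ynones into 3(2H)-furanones. The ynone reacts with the amine far faster than the hindered methacrylate.

Step 14
Reactants: 22 3(2H)-furanone
Product: 23 C5 primary alcohol
Conditions: HF·pyridine, pyridine, THF, 0 °C → rt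
Reagents that add atoms: none
Why: Buffered fluoride cleaves the silyl ether without the basicity of tetraalkylammonium fluoride, so the ester, the lactone and the furanone are untouched.

Step 15
Reactants: 23 C5 primary alcohol
Product: 24 C5 aldehyde
Conditions: Dess–Martin periodinane, NaHCO3, CH2Cl2, 0 °C
Reagents that add atoms: none
Why: Neutral oxidation to the α-acyloxy aldehyde, which is used crude to avoid epimerisation at C6.

Step 16
Reactants: 24 C5 aldehyde
Product: 25 macrocyclic Mannich base (5R)
Conditions: CrCl2 (10 equiv), NiCl2 (cat.), degassed DMSO, rt, 2 mM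
Reagents that add atoms: none
Why: Nozaki–Hiyama–Kishi reaction: zerovalent nickel inserts into the C4–Br bond, transmetalation to trivalent chromium gives an alkenylchromium species that adds to the C5 aldehyde. This closes the ten-membered carbocycle (nine-membered when counted through the furanone oxygen). Felkin–Anh addition anti to the C6–O bond, the usual sense for alkenylchromium reagents with α-oxygenated aldehydes, should give the 5,6-anti (5R) alcohol; the reagent tolerates ketone, esters and the amine.

Step 17
Reactants: 25 macrocyclic Mannich base (5R)
Product: 27 isogoiazensolide, via trimethylammonium iodide 26 (not isolated)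
Conditions: MeI, THF, rt; then aq. NaHCO3, CH2Cl2, rt
Reagents that add atoms: none
Why: N-Methylation turns the amine into a leaving group, and mild base removes the acidic C11 proton (E1cB) to unveil the C11=C13 methylene. Bicarbonate is too weak to touch the ester, the furanone or the allylic alcohol.

## Compound list

1 | 1,3-dithiane | C1CSCSC1 | starting material
2 | (S)-2-methylglycidol, [(2S)-2-methyloxiran-2-yl]methanol | C[C@]1(CO)CO1 | starting material
3 | 2-lithio-1,3-dithiane | [Li]C1SCCCS1 | intermediate
4 | lithium [(2S)-2-methyloxiran-2-yl]methanolate | [Li]OC[C@@]1(C)CO1 | intermediate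
5 | (2R)-3-(1,3-dithian-2-yl)-2-methylpropane-1,2-diol | C[C@@](O)(CC1SCCCS1)CO | intermediate
6 | 2-{[(4R)-2,2,4-trimethyl-1,3-dioxolan-4-yl]methyl}-1,3-dithiane | C[C@@]1(CC2SCCCS2)COC(C)(C)O1 | intermediate
7 | (S)-5-(hydroxymethyl)furan-2(5H)-one | O=C1O[C@H](CO)C=C1 | starting material
8 | (S)-5-[(tert-butyldiphenylsilyloxy)methyl]furan-2(5H)-one | O=C1O[C@H](CO[Si](c2ccccc2)(c2ccccc2)C(C)(C)C)C=C1 | intermediate
9 | dimethylmethyleneiminium iodide | C=[N+](C)C.[I-] | starting material
10 | 2-lithio derivative of 6 (carbanion at C8) | C[C@@]1(CC2([Li])SCCCS2)COC(C)(C)O1 | intermediate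
11 | lithium enolate of the C7 adduct (C6,C7-trans) | [Li]OC1=C[C@H](C2(C[C@]3(C)COC(C)(C)O3)SCCCS2)[C@@H](CO[Si](c2ccccc2)(c2ccccc2)C(C)(C)C)O1 | intermediate
12 | (3R,4S,5S)-5-[(tert-butyldiphenylsilyloxy)methyl]-3-[(dimethylamino)methyl]-4-(2-{[(4R)-2,2,4-trimethyl-1,3-dioxolan-4-yl]methyl}-1,3-dithian-2-yl)oxolan-2-one (3,4-trans, 4,5-trans) | CN(C)C[C@@H]1C(=O)O[C@H](CO[Si](c2ccccc2)(c2ccccc2)C(C)(C)C)[C@H]1C1(C[C@]2(C)COC(C)(C)O2)SCCCS1 | intermediate
13 | lactone as in 12 with the dithiane replaced by a C8 ketone | CN(C)C[C@@H]1C(=O)O[C@H](CO[Si](c2ccccc2)(c2ccccc2)C(C)(C)C)[C@H]1C(=O)C[C@]1(C)COC(C)(C)O1 | intermediate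
14 | (8S)-alcohol from 13 | CN(C)C[C@@H]1C(=O)O[C@H](CO[Si](c2ccccc2)(c2ccccc2)C(C)(C)C)[C@H]1[C@@H](O)C[C@]1(C)COC(C)(C)O1 | intermediate
15 | (8S)-methacrylate of 14 | CN(C)C[C@@H]1C(=O)O[C@H](CO[Si](c2ccccc2)(c2ccccc2)C(C)(C)C)[C@H]1[C@@H](OC(=O)C(C)=C)C[C@]1(C)COC(C)(C)O1 | intermediate
16 | diol from 15 (C1 primary OH, C10 tertiary OH, 10R) | CN(C)C[C@@H]1C(=O)O[C@H](CO[Si](c2ccccc2)(c2ccccc2)C(C)(C)C)[C@H]1[C@@H](OC(=O)C(C)=C)C[C@@](C)(O)CO | intermediate
17 | C1 aldehyde with free C10 hydroxyl | CN(C)C[C@@H]1C(=O)O[C@H](CO[Si](c2ccccc2)(c2ccccc2)C(C)(C)C)[C@H]1[C@@H](OC(=O)C(C)=C)C[C@@](C)(O)C=O | intermediate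
18 | C1 ethynyl carbinol (both C1 epimers), C10 hydroxyl free | CN(C)C[C@@H]1C(=O)O[C@H](CO[Si](c2ccccc2)(c2ccccc2)C(C)(C)C)[C@H]1[C@@H](OC(=O)C(C)=C)C[C@@](C)(O)C(O)C#C | intermediate
19 | as 18 with the alkyne carrying a 1-bromovinyl group (C4 bromide, C15 methylene) | CN(C)C[C@@H]1C(=O)O[C@H](CO[Si](c2ccccc2)(c2ccccc2)C(C)(C)C)[C@H]1[C@@H](OC(=O)C(C)=C)C[C@@](C)(O)C(O)C#CC(Br)=C | intermediate
20 | α′-hydroxy ynone (C1 ketone, C2≡C3, C4 bromide) | CN(C)C[C@@H]1C(=O)O[C@H](CO[Si](c2ccccc2)(c2ccccc2)C(C)(C)C)[C@H]1[C@@H](OC(=O)C(C)=C)C[C@@](C)(O)C(=O)C#CC(Br)=C | intermediate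
21 | β-(diethylamino) enone from 20 | CN(C)C[C@@H]1C(=O)O[C@H](CO[Si](c2ccccc2)(c2ccccc2)C(C)(C)C)[C@H]1[C@@H](OC(=O)C(C)=C)C[C@@](C)(O)C(=O)C=C(N(CC)CC)C(Br)=C | intermediate
22 | 3(2H)-furanone (10R) with 1-bromovinyl at C3, C5 silyl ether | CN(C)C[C@@H]1C(=O)O[C@H](CO[Si](c2ccccc2)(c2ccccc2)C(C)(C)C)[C@H]1[C@@H](OC(=O)C(C)=C)C[C@@]1(C)OC(C(Br)=C)=CC1=O | intermediate
23 | C5 primary alcohol from 22 | CN(C)C[C@@H]1C(=O)O[C@H](CO)[C@H]1[C@@H](OC(=O)C(C)=C)C[C@@]1(C)OC(C(Br)=C)=CC1=O | intermediate
24 | C5 aldehyde from 23 | CN(C)C[C@@H]1C(=O)O[C@H](C=O)[C@H]1[C@@H](OC(=O)C(C)=C)C[C@@]1(C)OC(C(Br)=C)=CC1=O | intermediate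
25 | 11,13-dihydro-13-(dimethylamino)isogoiazensolide (5R,6S,7R,8S,10R; C11 aminomethyl trans to C7–C8) | C=C(C)C(=O)O[C@H]1C[C@@]2(C)OC(=CC2=O)C(=C)[C@@H](O)[C@H]2OC(=O)[C@@H](CN(C)C)[C@@H]21 | intermediate
26 | trimethylammonium iodide of 25 | C=C(C)C(=O)O[C@H]1C[C@@]2(C)OC(=CC2=O)C(=C)[C@@H](O)[C@H]2OC(=O)[C@@H](C[N+](C)(C)C)[C@@H]21.[I-] | intermediate
27 | isogoiazensolide | C=C(C)C(=O)O[C@H]1C[C@@]2(C)OC(=CC2=O)C(=C)[C@@H](O)[C@H]2OC(=O)C(=C)[C@@H]21 | target

## Step count and least certain steps

Total: 17 steps. Longest linear sequence: 16 steps (steps 1, 2 and 4–17, from 1 and 2); step 3 is a one-step branch.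

**Step 4 (key step).**
- Risk: the alkyl-substituted dithiane anion is more basic and more hindered than aryl-stabilised ones. γ-Deprotonation of 8 with loss of the silyloxide and 1,2-attack at the lactone carbonyl can compete with conjugate addition, and enolate 11 may be protonated before the sparingly soluble salt 9 reaches it.
- Fallback, from 6 and 8, back at 12: the C7–C8 bond is made by a radical. Anion 10 is quenched with CO2 to give the dithiane carboxylic acid F1. Visible-light decarboxylation of F1 (2,4,5,6-tetra(9H-carbazol-9-yl)isophthalonitrile, Cs2CO3, DMF, blue light) in the presence of 8 generates a non-basic tertiary dithianyl radical, which should add to C7 anti to the C6 substituent (Giese addition) and give the simple adduct F2. Lithium diisopropylamide (THF, −78 °C) then forms the enolate of F2, where C11 is the only acidic site, and 9 aminomethylates it to 12.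

**Step 6.**
- Risk: poor reagent control. The two flanks of the C8 carbonyl (ring carbon C7 and the neopentyl-type C9 methylene) may not differ enough for the catalyst, the amine may tie up boron, and an unknown substrate bias may oppose the catalyst.
- Fallback, from 13, back at 15: the 8R alcohol F3 is made on purpose, with the (S)-catalyst or LiBH(s-Bu)3, whichever gives the cleaner epimer. F3 is esterified with inversion under Mitsunobu conditions (methacrylic acid, PPh3, diisopropyl azodicarboxylate, toluene, 0 °C → rt) to give 15 directly. Either C8 epimer can thus be funnelled into the route.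

**Step 11.**
- Risk: coupling at the second C–Br bond to a cross-conjugated enediyne, oxidative homocoupling of the alkyne, and polymerisation of the dihalide, all on a polar substrate that carries an amine and a diol.
- Fallback, from 17, back at 19: the coupling is moved off the substrate. Ethynyltrimethylsilane and a large excess of 1,1-dibromoethene are coupled with the same catalysts to the silyl bromo-enyne F4. K2CO3 in MeOH frees 2-bromobut-1-en-3-yne F5, which is used as a THF solution. EtMgBr (THF, 0 °C) converts F5 into its alkynyl Grignard reagent, which is added to aldehyde 17 at −78 °C to give 19 in one operation. Steps 10 and 11 are thereby merged.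

**Step 16.**
- Risk: poor facial selectivity at the aldehyde, because the conformation of the closing medium ring rather than the Felkin preference may decide C5. Protodebromination and dimerisation add to this if closure is slow.
- Fallback, from 24, back at 25: the closure is run without regard to C5. The 5S epimer F6, alone or mixed with 25, is oxidised with Dess–Martin periodinane to the C5 ketone F7. F7 is reduced with NaBH4 and CeCl3·7H2O (MeOH, −78 °C) or with catecholborane and the matching CBS catalyst. On the rigid bicycle, hydride should enter from the outer face, and the catalyst can override if it does not. C5 is then set by a ketone reduction instead of by the carbon–carbon bond formation.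

## Further compounds

F1 | step 4 | 2-{[(4R)-2,2,4-trimethyl-1,3-dioxolan-4-yl]methyl}-1,3-dithiane-2-carboxylic acid | C[C@@]1(CC2(C(=O)O)SCCCS2)COC(C)(C)O1
F2 | step 4 | conjugate adduct without C13: (4S,5S)-5-[(tert-butyldiphenylsilyloxy)methyl]-4-(2-{[(4R)-2,2,4-trimethyl-1,3-dioxolan-4-yl]methyl}-1,3-dithian-2-yl)oxolan-2-one (4,5-trans) | O=C1C[C@H](C2(C[C@]3(C)COC(C)(C)O3)SCCCS2)[C@@H](CO[Si](c2ccccc2)(c2ccccc2)C(C)(C)C)O1
F3 | step 6 | (8R)-alcohol, C8 epimer of 14 | CN(C)C[C@@H]1C(=O)O[C@H](CO[Si](c2ccccc2)(c2ccccc2)C(C)(C)C)[C@H]1[C@H](O)C[C@]1(C)COC(C)(C)O1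
F4 | step 11 | (3-bromobut-3-en-1-yn-1-yl)trimethylsilane | C=C(Br)C#C[Si](C)(C)C
F5 | step 11 | 2-bromobut-1-en-3-yne | C=C(Br)C#C
F6 | step 16 | (5S)-alcohol, C5 epimer of 25 | C=C(C)C(=O)O[C@H]1C[C@@]2(C)OC(=CC2=O)C(=C)[C@H](O)[C@H]2OC(=O)[C@@H](CN(C)C)[C@@H]21
F7 | step 16 | C5 ketone from 25 and F6 | C=C(C)C(=O)O[C@H]1C[C@@]2(C)OC(=CC2=O)C(=C)C(=O)[C@H]2OC(=O)[C@@H](CN(C)C)[C@@H]21
A1 | alternative 1 | isogoiazensolide C5 triethylsilyl ether | C=C(C)C(=O)O[C@H]1C[C@@]2(C)OC(=CC2=O)C(=C)[C@@H](O[Si](CC)(CC)CC)[C@H]2OC(=O)C(=C)[C@@H]21
A2 | alternative 1 | bicyclic C7-ethynyl C6-carbinol with C5 triethylsilyl ether and C8 methacrylate | C=C(C)C(=O)O[C@H]1C[C@@]2(C)OC(=CC2=O)C(=C)[C@@H](O[Si](CC)(CC)CC)[C@@H](O)[C@@H]1C#C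
A3 | alternative 2 | bicyclic furanone with C8 ketone, C4 and C11 methylene groups, C5 silyl ether | O=C1C[C@@]2(C)OC(=CC2=O)C[C@@H](O[Si](C)(C)C(C)(C)C)[C@H]2OC(=O)C[C@@H]21
A4 | alternative 2 | open-chain lactone carrying the C8 trimethylsilyl enol ether and the 2-methyl-3-(trimethylsilyloxy)furan | C=C(O[Si](C)(C)C)[C@H]1CC(=O)O[C@@H]1[C@H](O[Si](C)(C)C(C)(C)C)Cc1cc(O[Si](C)(C)C)c(C)o1
A5 | alternative 3 | ten-membered 1,3-diketone | CC(C)(C)[Si](C)(C)O[C@H]1C[C@@](C)(O[Si](CC)(CC)CC)C(=O)CC(=O)C(=C)[C@@H](O[Si](C)(C)C(C)(C)C)[C@H]2OC(=O)C[C@@H]21
A6 | alternative 3 | eleven-membered S-(2-oxoalkyl) thioester (sulfur between C2 and C3) | CC(C)(C)[Si](C)(C)O[C@H]1C[C@@](C)(O[Si](CC)(CC)CC)C(=O)CSC(=O)C(=C)[C@@H](O[Si](C)(C)C(C)(C)C)[C@H]2OC(=O)C[C@@H]21
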